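The route rests on forming the bond between ring carbon C6 and the benzylic, allylic C1′H2 last, from two complete halves. C1′–C2′=C3′(CH3)–C4′ is read as an isoprene unit. It enters as a 2-substituted butadiene, installed together with the C5′ carbinol by asymmetric isoprenylation of a C15 enal. Iron-catalysed 1,4-H–B addition then turns it into an (E)-allylboronate. The key α-selective allyl–aryl Suzuki–Miyaura coupling with a bis-silylated 2-bromo-6-methylhydroquinone exploits two features: C1′ is the primary end of an allyl unit whose other end, C3′, is fully substituted, and C6 lies beside the bulky O1 silyl ether. One fluoride treatment then frees all four hydroxyls.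

Key step: step 11

Remark: ring atoms are C1 (C–OH between methyl and chain), C2 (C–CH3), C4 (second C–OH) and C6 (chain-bearing carbon). Chain atoms run from C1′ (ArCH2) to C16′ (CH2OH). (2E,6E)-Farnesyl acetate as a single isomer, isoprene, (−)-B-methoxydiisopinocampheylborane and 4-hydroxy-3-methylbenzaldehyde are assumed to be commercial.

Step 1
Reactants: 1 (2E,6E)-farnesyl acetate
Product: 2 (2E,6E,10E)-12-hydroxy-3,7,11-trimethyldodeca-2,6,10-trien-1-yl acetate
Conditions: SeO2 (cat.), t-BuOOH, salicylic acid (cat.), CH2Cl2, 0 °C to rt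
Reagents that add atoms: tert-butyl hydroperoxide (terminal oxygen source via SeO2), CC(C)(C)OO
Why: Sharpless SeO2/t-BuOOH allylic oxidation (ene reaction, then [2,3]-shift) attacks the most electron-rich terminal trisubstituted alkene at its E-methyl group, the C2 alkene being deactivated by the allylic acetate, so the (E)-allylic alcohol should result.

Step 2
Reactants: 2 12-hydroxyfarnesyl acetate
Product: 3 (2E,6E,10E)-12-(tert-butyldimethylsilyloxy)-3,7,11-trimethyldodeca-2,6,10-trien-1-yl acetate
Conditions: TBSCl, imidazole, DMF, rt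
Reagents that add atoms: tert-butyldimethylsilyl chloride, CC(C)(C)[Si](C)(C)Cl
Why: Corey silylation of the only free hydroxyl, with the acetate untouched.

Step 3
Reactants: 3 silyl ether acetate
Product: 4 (2E,6E,10E)-12-(tert-butyldimethylsilyloxy)-3,7,11-trimethyldodeca-2,6,10-trien-1-ol
Conditions: K2CO3 (cat.), MeOH, rt
Reagents that add atoms: none
Why: Base-catalysed transesterification (Zemplén-type methanolysis) removes the acetate, while the alkyl TBS ether is stable to carbonate in methanol.

Step 4
Reactants: 4 allylic alcohol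
Product: 5 (2E,6E,10E)-12-(tert-butyldimethylsilyloxy)-3,7,11-trimethyldodeca-2,6,10-trienal
Conditions: MnO2, CH2Cl2, rt
Reagents that add atoms: none
Why: MnO2 oxidation is selective for allylic alcohols and should give the (2E)-enal without over-oxidation or loss of alkene geometry.

Step 5
Reactants: 5 C15 enal
Product: 7 (5S,6E,10E,14E)-16-(tert-butyldimethylsilyloxy)-7,11,15-trimethyl-3-methylidenehexadeca-1,6,10,14-tetraen-5-ol, via diisopinocampheylborinate ester 6 (not isolated)
Conditions: isoprene, KTMP (n-BuLi, KOt-Bu, TMP-H), THF, −78 °C; (−)-Ipc2BOMe; BF3·OEt2; then 5, −78 °C; HOCH2CH2NH2 work-up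
Reagents that add atoms: isoprene, C=CC(C)=C; (−)-B-methoxydiisopinocampheylborane (boron and Ipc groups stay only in 6), COB([C@@H]1C[C@@H]2C[C@H]([C@H]1C)C2(C)C)[C@@H]1C[C@@H]2C[C@H]([C@H]1C)C2(C)C
Why: Brown asymmetric allylboration with the B-isoprenyl reagent proceeds through a closed chair transition state in which the Ipc groups derived from (+)-α-pinene direct attack to the Si face of the enal, which sets C5′ as S and gives 1,2-addition only.

Step 6
Reactants: 7 (S)-dienol
Product: 8 (5S,6E,10E,14E)-5,16-bis(tert-butyldimethylsilyloxy)-7,11,15-trimethyl-3-methylidenehexadeca-1,6,10,14-tetraene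
Conditions: TBSCl, imidazole, DMF, rt
Reagents that add atoms: tert-butyldimethylsilyl chloride, CC(C)(C)[Si](C)(C)Cl
Why: Corey silylation under non-acidic conditions neither ionises nor epimerises C5′ and leaves no protic group for the low-valent iron catalyst of step 10.

Step 7
Reactants: 9 4-hydroxy-3-methylbenzaldehyde
Product: 10 3-bromo-4-hydroxy-5-methylbenzaldehyde
Conditions: Br2, AcOH, rt
Reagents that add atoms: bromine, BrBr
Why: In this electrophilic aromatic bromination the hydroxyl (ortho) and the formyl group (meta) direct to the same free carbon, the other ortho site carrying methyl and the para site the aldehyde.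

Step 8
Reactants: 10 bromo aldehyde
Product: 12 2-bromo-6-methylbenzene-1,4-diol, via aryl formate 11 (not isolated)
Conditions: H2O2, NaOH, H2O/THF, 0 °C to rt, N2; then acidify
Reagents that add atoms: hydrogen peroxide, OO
Why: In the Dakin oxidation hydroperoxide adds to the aldehyde, the para-hydroxyaryl group migrates to oxygen and the formate is saponified in situ, which fixes the 1,4-diol with bromine and methyl flanking the same oxygen.

Step 9
Reactants: 12 bromohydroquinone
Product: 13 1-bromo-2,5-bis(tert-butyldimethylsilyloxy)-3-methylbenzene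
Conditions: TBSCl, imidazole, DMF, rt to 40 °C
Reagents that add atoms: tert-butyldimethylsilyl chloride, CC(C)(C)[Si](C)(C)Cl
Why: Corey silylation of both phenols gives ethers that are inert to Pd(0) and leave together with the alkyl silyl ethers in the final fluoride step.

Step 10
Reactants: 8 silylated diene
Product: 14 2-[(2E,5S,6E,10E,14E)-5,16-bis(tert-butyldimethylsilyloxy)-3,7,11,15-tetramethylhexadeca-2,6,10,14-tetraen-1-yl]-4,4,5,5-tetramethyl-1,3,2-dioxaborolane
Conditions: HBpin, (2-iminopyridine)FeCl2 (5 mol %), Mg (10 mol %), Et2O, 23 °C; filtration through a short silica pad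
Reagents that add atoms: pinacolborane, B1OC(C)(C)C(C)(C)O1
Why: In the iron-catalysed 1,4-hydroboration of a 2-substituted 1,3-diene the diene binds s-cis (η4) to the low-valent iron centre, hydrogen goes to the exocyclic methylene (new C3′ methyl) and boron to the unhindered C1′, which should give the linear (E)-allylboronate and leave the isolated trisubstituted alkenes alone.

Step 11
Reactants: 14 (E)-allylboronate; 13 aryl bromide
Product: 15 tetrakis-TBS ether of the target (O1, O4, O5′, O16′ silylated; 2′E,5′S,6′E,10′E,14′E)
Conditions: Pd-PEPPSI-IPent (3 mol %), K3PO4 (2 M aq), THF, 45 °C, degassed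
Reagents that add atoms: none
Why: This is a Suzuki–Miyaura allyl–aryl coupling under α-selective conditions: Pd(0)–NHC inserts into the C6–Br bond of 13, base-assisted transmetalation of 14 gives an aryl(allyl)palladium species that equilibrates through its η3 form, and reductive elimination occurs from the primary σ-allyl terminus C1′. The closest known reaction type is the linear-selective prenylation and geranylation of aryl halides with 3,3-disubstituted allyl pinacolboronates. No ring is closed and no stereocentre is formed, and C5′ is remote and untouched. The step needs site selectivity (C1′ over tertiary C3′), which is secured by the fully substituted C3′ terminus and by the ortho O1 silyl ether on the aryl ligand, since together they make a quaternary benzylic centre prohibitive. It also needs retention of the 2′E geometry, which is secured because the η3-allyl is born from (E)-14 with the large C4′ branch syn and the methyl anti, its preferred arrangement, and because reductive elimination is fast at a bulky ligand and mild temperature. Ring regiochemistry is settled because bromine marks C6 from step 7 on, and the allylic silyl ethers at C5′ and C16′ are not ionised by Pd(0).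

Step 12
Reactants: 15 tetrasilyl ether
Product: 16 2-[(2E,5S,6E,10E,14E)-5,16-dihydroxy-3,7,11,15-tetramethylhexadeca-2,6,10,14-tetraen-1-yl]-6-methylbenzene-1,4-diol (target)
Conditions: TBAF, AcOH, THF, 0 °C to rt, Ar
Reagents that add atoms: none
Why: Fluoride-induced desilylation is buffered with acetic acid and run under argon, so the phenoxides are protonated at once and the hydroquinone is not oxidised, while the absence of strong acid protects the ionisable C5′ allylic alcohol and its configuration.

Compound list
1 | (2E,6E)-farnesyl acetate | CC(C)=CCC/C(C)=C/CC/C(C)=C/COC(C)=O | starting material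
2 | (2E,6E,10E)-12-hydroxyfarnesyl acetate | C/C(=C\CC/C(C)=C/CC/C(C)=C/COC(C)=O)CO | intermediate
3 | (2E,6E,10E)-12-(TBS-oxy)farnesyl acetate | C/C(=C\CC/C(C)=C/CC/C(C)=C/COC(C)=O)CO[Si](C)(C)C(C)(C)C | intermediate
4 | (2E,6E,10E)-12-(TBS-oxy)farnesol | C/C(=C\CC/C(C)=C/CC/C(C)=C/CO)CO[Si](C)(C)C(C)(C)C | intermediate
5 | (2E,6E,10E)-12-(TBS-oxy)farnesal | C/C(=C\CC/C(C)=C/CC/C(C)=C/C=O)CO[Si](C)(C)C(C)(C)C | intermediate
6 | diisopinocampheylborinate ester of 7 (not isolated) | C/C(=C\CC/C(C)=C/CC/C(C)=C/[C@@H](OB([C@@H]1C[C@@H]2C[C@H]([C@H]1C)C2(C)C)[C@@H]1C[C@@H]2C[C@H]([C@H]1C)C2(C)C)CC(=C)C=C)CO[Si](C)(C)C(C)(C)C | intermediate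
7 | (5S,6E,10E,14E)-16-(TBS-oxy)-7,11,15-trimethyl-3-methylidenehexadeca-1,6,10,14-tetraen-5-ol | C/C(=C\CC/C(C)=C/CC/C(C)=C/[C@@H](O)CC(=C)C=C)CO[Si](C)(C)C(C)(C)C | intermediate
8 | (5S)-5,16-bis(TBS-oxy) diene | C/C(=C\CC/C(C)=C/CC/C(C)=C/[C@@H](O[Si](C)(C)C(C)(C)C)CC(=C)C=C)CO[Si](C)(C)C(C)(C)C | intermediate
9 | 4-hydroxy-3-methylbenzaldehyde | Cc1cc(C=O)ccc1O | starting material
10 | 3-bromo-4-hydroxy-5-methylbenzaldehyde | Cc1cc(C=O)cc(Br)c1O | intermediate
11 | 3-bromo-4-hydroxy-5-methylphenyl formate (not isolated) | Cc1cc(OC=O)cc(Br)c1O | intermediate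
12 | 2-bromo-6-methylbenzene-1,4-diol | Cc1cc(O)cc(Br)c1O | intermediate
13 | 1-bromo-2,5-bis(TBS-oxy)-3-methylbenzene | Cc1cc(O[Si](C)(C)C(C)(C)C)cc(Br)c1O[Si](C)(C)C(C)(C)C | intermediate
14 | (2E,5S,6E,10E,14E)-allyl pinacolboronate | C/C(=C\CC/C(C)=C/CC/C(C)=C/[C@@H](O[Si](C)(C)C(C)(C)C)C/C(C)=C/CB1OC(C)(C)C(C)(C)O1)CO[Si](C)(C)C(C)(C)C | intermediate
15 | tetrakis-TBS ether of the target | C/C(=C\CC/C(C)=C/CC/C(C)=C/[C@@H](O[Si](C)(C)C(C)(C)C)C/C(C)=C/Cc1cc(O[Si](C)(C)C(C)(C)C)cc(C)c1O[Si](C)(C)C(C)(C)C)CO[Si](C)(C)C(C)(C)C | intermediate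
16 | CNP0151872.1 | C/C(=C\CC/C(C)=C/CC/C(C)=C/[C@@H](O)C/C(C)=C/Cc1cc(O)cc(C)c1O)CO | target

Total steps: 12. Longest linear sequence: 9 steps (1–6, 10–12).

Steps most likely to fail

1. Step 11.
- **What may go wrong.** Transmetalation with allyl transposition places palladium first on C3′. Rotation in that σ-allyl form before it collapses to the η3 form would erode the 2′E geometry. Bond formation at C3′, protodeboronation of the boronate and base-induced loss of the aryl silyl groups are further drains.
- **Fallback.** The polarity is reversed and the coupling becomes a neutral Stille allylation. It sets out from 14 and 13 and returns at 15. Boronate 14 is oxidised with NaBO3 in THF/H2O to the (E)-allylic alcohol F1, which is acetylated (Ac2O, pyridine) to the allylic acetate F2. Bromide 13 is stannylated with (Bu3Sn)2 and Pd(PPh3)4 in hot toluene to the aryl stannane F3. Coupling of F2 with F3 (Pd(dba)2, LiCl, DMF) enters the η3-allyl directly by ionisation, so it should join at the primary terminus with the alkene geometry kept. No aqueous base touches the silyl ethers, and the product is 15.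

2. Step 10.
- **What may go wrong.** The low-valent iron catalyst may be deactivated by trace protic or coordinating impurities. Boron may be delivered to the exocyclic methylene, or 1,2-addition to the vinyl group may occur.
- **Fallback.** The trisubstituted alkene is built by alkyne carbometalation instead. The path sets out from 5 and returns at 14. Enal 5 is propargylated with allenyl pinacolboronate under chiral phosphoric acid catalysis (the TRIP enantiomer chosen for Si-face attack) to the (S)-homopropargylic alcohol F4, which is silylated to the TBS ether F5. Negishi zirconium-catalysed methylalumination (Me3Al, Cp2ZrCl2) followed by iodine gives the (E)-vinyl iodide F6. Iodine–lithium exchange (t-BuLi, −78 °C) and addition of ClCH2Bpin form an ate complex, whose Matteson-type 1,2-shift delivers 14 with retention of geometry.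

3. Step 12.
- **What may go wrong.** The liberated hydroquinone may oxidise in air in the fluoride medium, and cleavage of the hindered O1 silyl ether may be slow, so that mixtures of oxidation states and partly protected material arise.
- **Fallback.** Purification is moved to the quinone level. The path sets out from 15 and returns at 16. All silyl groups are removed with unbuffered TBAF, and the crude product is deliberately oxidised with Ag2O to the benzoquinone diol F7, which is stable to chromatography. Two-phase reduction with aqueous Na2S2O4 (Et2O/H2O) directly before isolation gives 16.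

Further compounds
F1 | step 11 | (2E,5S,6E,10E,14E)-5,16-bis(TBS-oxy)-3,7,11,15-tetramethylhexadeca-2,6,10,14-tetraen-1-ol | C/C(=C\CC/C(C)=C/CC/C(C)=C/[C@@H](O[Si](C)(C)C(C)(C)C)C/C(C)=C/CO)CO[Si](C)(C)C(C)(C)C
F2 | step 11 | acetate of F1 | C/C(=C\CC/C(C)=C/CC/C(C)=C/[C@@H](O[Si](C)(C)C(C)(C)C)C/C(C)=C/COC(C)=O)CO[Si](C)(C)C(C)(C)C
F3 | step 11 | [2,5-bis(TBS-oxy)-3-methylphenyl]tributylstannane | Cc1cc(O[Si](C)(C)C(C)(C)C)cc([Sn](CCCC)(CCCC)CCCC)c1O[Si](C)(C)C(C)(C)C
F4 | step 10 | (4S,5E,9E,13E)-15-(TBS-oxy)-6,10,14-trimethylpentadeca-5,9,13-trien-1-yn-4-ol | C/C(=C\CC/C(C)=C/CC/C(C)=C/[C@@H](O)CC#C)CO[Si](C)(C)C(C)(C)C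
F5 | step 10 | TBS ether of F4 | C/C(=C\CC/C(C)=C/CC/C(C)=C/[C@@H](O[Si](C)(C)C(C)(C)C)CC#C)CO[Si](C)(C)C(C)(C)C
F6 | step 10 | (1E,4S,5E,9E,13E)-4,15-bis(TBS-oxy)-1-iodo-2,6,10,14-tetramethylpentadeca-1,5,9,13-tetraene | C/C(=C\CC/C(C)=C/CC/C(C)=C/[C@@H](O[Si](C)(C)C(C)(C)C)C/C(C)=C/I)CO[Si](C)(C)C(C)(C)C
F7 | step 12 | 2-[(2E,5S,6E,10E,14E)-5,16-dihydroxy-3,7,11,15-tetramethylhexadeca-2,6,10,14-tetraen-1-yl]-6-methyl-1,4-benzoquinone | C/C(=C\CC/C(C)=C/CC/C(C)=C/[C@@H](O)C/C(C)=C/CC1=CC(=O)C=C(C)C1=O)CO
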